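The route cuts the O1–C2 bond of the dihydrofuran ring. Because the free 4-hydroxyphenyl ring sits directly on C2, taking two electrons from this phenol at an anode converts the neighbouring CH2 of an open-chain (S)-1,1,2-triarylethane into the exocyclic carbon of a p-quinone methide. The hydroxyl oxygen (O1) on the ester-bearing benzo ring then adds to that carbon, which closes the five-membered ring and sets the C2 aryl trans to the C3 aryl in a single operation. The precursor carries both reacting phenols free, the resorcinol ring as bulky triisopropylsilyl ethers and a methyl ester at the future C5; C3 is set by an enantioconvergent nickel-catalysed Negishi arylation, and the stilbene arm is attached by Horner–Wadsworth–Emmons olefination.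

Key step: step 6

Assumption: the enantiomer of the bis(oxazoline) ligand in step 4 that gives the (S)-configured product is fixed in a trial coupling; both enantiomers of the ligand are available.

Step 1
Reactants: 1 methyl 3-formyl-4-hydroxybenzoate
Product: 2 methyl 4-(benzyloxy)-3-formylbenzoate
Conditions: BnBr, K2CO3, DMF, 23 °C
Reagents that add atoms: benzyl bromide, BrCc1ccccc1
Why: Williamson etherification of the acidic salicylaldehyde-type phenol masks it as an ether that survives the organometallic steps and is later removed by hydrogenolysis.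

Step 2
Reactants: 3 4-(benzyloxy)benzyl chloride; 2 methyl 4-(benzyloxy)-3-formylbenzoate
Product: 5 racemic methyl 4-(benzyloxy)-3-{2-[4-(benzyloxy)phenyl]-1-hydroxyethyl}benzoate, via 4-(benzyloxy)benzylmagnesium chloride 4 (not isolated)
Conditions: Mg, THF, 0 °C (slow addition of 3); then 2, THF, −78 °C; aq. NH4Cl
Reagents that add atoms: none
Why: Grignard 1,2-addition of the benzylic magnesium reagent to the aldehyde should be far faster than attack on the methyl ester at −78 °C, and the carbinol centre is deliberately racemic because it is erased and reset in step 4.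

Step 3
Reactants: 6 5-bromobenzene-1,3-diol
Product: 7 1-bromo-3,5-bis(triisopropylsilyloxy)benzene
Conditions: i-Pr3SiCl, imidazole, DMF, 23 °C
Reagents that add atoms: chlorotriisopropylsilane, CC(C)[Si](Cl)(C(C)C)C(C)C
Why: Imidazole-promoted O-silylation caps both resorcinol oxygens as hindered silyl ethers that tolerate organomagnesium and organozinc chemistry, hydrogenolysis, anodic oxidation and hydride reduction.

Step 4
Reactants: 7 1-bromo-3,5-bis(triisopropylsilyloxy)benzene; 5 racemic methyl 4-(benzyloxy)-3-{2-[4-(benzyloxy)phenyl]-1-hydroxyethyl}benzoate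
Product: 12 methyl 4-(benzyloxy)-3-[(1S)-2-[4-(benzyloxy)phenyl]-1-[3,5-bis(triisopropylsilyloxy)phenyl]ethyl]benzoate, via [3,5-bis(triisopropylsilyloxy)phenyl]magnesium bromide 8 (not isolated), via [3,5-bis(triisopropylsilyloxy)phenyl]zinc iodide 9 (not isolated), via racemic mesylate 10 (not isolated), via racemic benzylic iodide 11 (not isolated)
Conditions: (a) 7, Mg, THF, 50 °C; then ZnI2, THF, 23 °C; (b) 5, MsCl, Et3N, CH2Cl2, −20 °C; (c) LiI, NiBr2(diglyme) (10 mol%), chiral methylene-bridged bis(oxazoline) (13 mol%), CH2Cl2–THF, −45 → −20 °C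
Reagents that add atoms: none
Why: In this enantioconvergent nickel-catalysed Negishi arylation the racemic mesylate is turned by LiI into the iodide, the low-valent nickel–bis(oxazoline) complex converts both enantiomers into one planar benzylic radical, and the chiral aryl-nickel species sets the (S) centre under catalyst control on radical capture and reductive elimination, with the ortho-substituted ring placed on the electrophile and the unhindered 3,5-disubstituted ring on zinc.

Step 5
Reactants: 12 methyl 4-(benzyloxy)-3-[(1S)-2-[4-(benzyloxy)phenyl]-1-[3,5-bis(triisopropylsilyloxy)phenyl]ethyl]benzoate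
Product: 13 methyl 3-[(1S)-1-[3,5-bis(triisopropylsilyloxy)phenyl]-2-(4-hydroxyphenyl)ethyl]-4-hydroxybenzoate
Conditions: H2 (1 atm), 10% Pd/C, EtOAc–EtOH, 23 °C
Reagents that add atoms: none
Why: Catalytic hydrogenolysis should cleave only the two benzyl aryl ethers, since the silyl ethers, the ester and the all-carbon C–H stereocentre offer no hydrogenolysable bond.

Step 6
Reactants: 13 methyl 3-[(1S)-1-[3,5-bis(triisopropylsilyloxy)phenyl]-2-(4-hydroxyphenyl)ethyl]-4-hydroxybenzoate
Product: 15 methyl (2S,3S)-3-[3,5-bis(triisopropylsilyloxy)phenyl]-2-(4-hydroxyphenyl)-2,3-dihydro-1-benzofuran-5-carboxylate, via p-quinone methide 14 (not isolated)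
Conditions: undivided cell, graphite anode, Pt cathode, constant current (5 mA cm−2, 2.1 F mol−1), LiClO4 (0.1 M), AcOH (2 equiv), CH2Cl2–MeOH 4:1, 0 °C
Reagents that add atoms: none
Why: At the carbon anode the unsubstituted 4-alkylphenol ring of 13 should be the first site to lose two electrons and two protons (the second from the benzylic CH2), giving p-quinone methide 14 while the protons are reduced to H2 at the cathode. The closest known reaction type is the anodic or quinone-mediated oxidation of 4-alkylphenols to p-quinone methides with heteroatom capture, and the closure itself parallels phenylcoumaran formation in lignan chemistry. The benzo-ring hydroxyl adds to the exocyclic carbon in a 5-exo-trig 1,6-addition (oxa-Michael type), forming the O1–C2 bond and returning the oxidised ring to a free phenol. C2 is set by the existing C3 centre: the oxygen should approach the face anti to the C3 aryl group, and since the addition can revert through 14, any cis isomer should drain to the more stable trans (2S,3S) product while C3 itself is not touched. The step needs site-selective oxidation, which is secured because the benzo-ring phenol is deactivated by its para ester and kept un-ionised by the AcOH buffer, and because the resorcinol ring is capped by bulky silyl groups that shield its nucleophilic carbons from the oxidised ring. Methanol or ipso adducts are reversible and should funnel to 15 in the mildly acidic electrolyte, and the charge is limited to prevent further oxidation of 15 to the benzofuran.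

Step 7
Reactants: 15 methyl (2S,3S)-3-[3,5-bis(triisopropylsilyloxy)phenyl]-2-(4-hydroxyphenyl)-2,3-dihydro-1-benzofuran-5-carboxylate
Product: 16 methyl (2S,3S)-3-[3,5-bis(triisopropylsilyloxy)phenyl]-2-[4-(triisopropylsilyloxy)phenyl]-2,3-dihydro-1-benzofuran-5-carboxylate
Conditions: i-Pr3SiCl, imidazole, DMF, 23 °C
Reagents that add atoms: chlorotriisopropylsilane, CC(C)[Si](Cl)(C(C)C)C(C)C
Why: Silylation of the only free phenol prevents the aluminium hydride and the strong base used later from reopening the dihydrofuran through a phenoxide-driven quinone methide.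

Step 8
Reactants: 16 methyl (2S,3S)-3-[3,5-bis(triisopropylsilyloxy)phenyl]-2-[4-(triisopropylsilyloxy)phenyl]-2,3-dihydro-1-benzofuran-5-carboxylate
Product: 17 {(2S,3S)-3-[3,5-bis(triisopropylsilyloxy)phenyl]-2-[4-(triisopropylsilyloxy)phenyl]-2,3-dihydro-1-benzofuran-5-yl}methanol
Conditions: i-Bu2AlH, CH2Cl2, −78 → 0 °C; aq. potassium sodium tartrate
Reagents that add atoms: none
Why: Diisobutylaluminium hydride reduction of the methyl ester to the primary benzylic alcohol leaves aryl silyl ethers and both stereocentres untouched.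

Step 9
Reactants: 17 {(2S,3S)-3-[3,5-bis(triisopropylsilyloxy)phenyl]-2-[4-(triisopropylsilyloxy)phenyl]-2,3-dihydro-1-benzofuran-5-yl}methanol
Product: 18 (2S,3S)-5-(bromomethyl)-3-[3,5-bis(triisopropylsilyloxy)phenyl]-2-[4-(triisopropylsilyloxy)phenyl]-2,3-dihydro-1-benzofuran
Conditions: CBr4, PPh3, CH2Cl2, 0 °C; used at once
Reagents that add atoms: tetrabromomethane, BrC(Br)(Br)Br
Why: The Appel reaction brominates the primary benzylic alcohol under neutral conditions, which suits the acid-sensitive p-alkoxybenzylic system.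

Step 10
Reactants: 18 (2S,3S)-5-(bromomethyl)-3-[3,5-bis(triisopropylsilyloxy)phenyl]-2-[4-(triisopropylsilyloxy)phenyl]-2,3-dihydro-1-benzofuran
Product: 19 diethyl ({(2S,3S)-3-[3,5-bis(triisopropylsilyloxy)phenyl]-2-[4-(triisopropylsilyloxy)phenyl]-2,3-dihydro-1-benzofuran-5-yl}methyl)phosphonate
Conditions: P(OEt)3 (neat), 110 °C
Reagents that add atoms: triethyl phosphite, CCOP(OCC)OCC
Why: The Michaelis–Arbuzov reaction of a reactive benzylic bromide with triethyl phosphite gives the phosphonate with loss of bromoethane and involves neither acid nor base.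

Step 11
Reactants: 20 3,5-dihydroxybenzaldehyde
Product: 21 3,5-bis(triisopropylsilyloxy)benzaldehyde
Conditions: i-Pr3SiCl, imidazole, DMF, 23 °C
Reagents that add atoms: chlorotriisopropylsilane, CC(C)[Si](Cl)(C(C)C)C(C)C
Why: Imidazole-promoted silylation gives the aldehyde partner with the same fluoride-labile protection as the rest of the molecule.

Step 12
Reactants: 19 diethyl ({(2S,3S)-3-[3,5-bis(triisopropylsilyloxy)phenyl]-2-[4-(triisopropylsilyloxy)phenyl]-2,3-dihydro-1-benzofuran-5-yl}methyl)phosphonate; 21 3,5-bis(triisopropylsilyloxy)benzaldehyde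
Product: 22 (2S,3S)-3-[3,5-bis(triisopropylsilyloxy)phenyl]-5-{(E)-2-[3,5-bis(triisopropylsilyloxy)phenyl]ethenyl}-2-[4-(triisopropylsilyloxy)phenyl]-2,3-dihydro-1-benzofuran
Conditions: NaH, 15-crown-5 (cat.), THF, 0 → 23 °C
Reagents that add atoms: none
Why: Horner–Wadsworth–Emmons olefination of an aryl aldehyde with a benzylic phosphonate anion should give the (E)-stilbene, and the non-nucleophilic base spares the aryl silyl ethers and the C2 and C3 centres.

Step 13
Reactants: 22 (2S,3S)-3-[3,5-bis(triisopropylsilyloxy)phenyl]-5-{(E)-2-[3,5-bis(triisopropylsilyloxy)phenyl]ethenyl}-2-[4-(triisopropylsilyloxy)phenyl]-2,3-dihydro-1-benzofuran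
Product: 23 (2S,3S)-trans-delta-viniferin
Conditions: Bu4NF, AcOH (6 equiv each), THF, 0 °C, argon, dark
Reagents that add atoms: none
Why: Fluoride-induced cleavage of the five aryl silyl ethers, buffered with acetic acid, frees all phenols in one operation without strong acid or free phenoxide, so the dihydrofuran ring and both stereocentres should be retained.

Compound list
1 | methyl 3-formyl-4-hydroxybenzoate | COC(=O)c1ccc(O)c(C=O)c1 | starting material
2 | methyl 4-(benzyloxy)-3-formylbenzoate | COC(=O)c1ccc(OCc2ccccc2)c(C=O)c1 | intermediate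
3 | 4-(benzyloxy)benzyl chloride | ClCc1ccc(OCc2ccccc2)cc1 | starting material
4 | 4-(benzyloxy)benzylmagnesium chloride | Cl[Mg]Cc1ccc(OCc2ccccc2)cc1 | intermediate (not isolated)
5 | racemic methyl 4-(benzyloxy)-3-{2-[4-(benzyloxy)phenyl]-1-hydroxyethyl}benzoate | COC(=O)c1ccc(OCc2ccccc2)c(C(O)Cc2ccc(OCc3ccccc3)cc2)c1 | intermediate
6 | 5-bromobenzene-1,3-diol | Oc1cc(O)cc(Br)c1 | starting material
7 | 1-bromo-3,5-bis(triisopropylsilyloxy)benzene | Brc1cc(O[Si](C(C)C)(C(C)C)C(C)C)cc(O[Si](C(C)C)(C(C)C)C(C)C)c1 | intermediate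
8 | [3,5-bis(triisopropylsilyloxy)phenyl]magnesium bromide | Br[Mg]c1cc(O[Si](C(C)C)(C(C)C)C(C)C)cc(O[Si](C(C)C)(C(C)C)C(C)C)c1 | intermediate (not isolated)
9 | [3,5-bis(triisopropylsilyloxy)phenyl]zinc iodide | I[Zn]c1cc(O[Si](C(C)C)(C(C)C)C(C)C)cc(O[Si](C(C)C)(C(C)C)C(C)C)c1 | intermediate (not isolated)
10 | racemic methyl 4-(benzyloxy)-3-{2-[4-(benzyloxy)phenyl]-1-[(methylsulfonyl)oxy]ethyl}benzoate | COC(=O)c1ccc(OCc2ccccc2)c(C(OS(C)(=O)=O)Cc2ccc(OCc3ccccc3)cc2)c1 | intermediate (not isolated)
11 | racemic methyl 4-(benzyloxy)-3-{2-[4-(benzyloxy)phenyl]-1-iodoethyl}benzoate | COC(=O)c1ccc(OCc2ccccc2)c(C(I)Cc2ccc(OCc3ccccc3)cc2)c1 | intermediate (not isolated)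
12 | methyl 4-(benzyloxy)-3-[(1S)-2-[4-(benzyloxy)phenyl]-1-[3,5-bis(triisopropylsilyloxy)phenyl]ethyl]benzoate | c1ccccc1COc1ccc(C[C@H](c2cc(C(=O)OC)ccc2OCc2ccccc2)c2cc(O[Si](C(C)C)(C(C)C)C(C)C)cc(O[Si](C(C)C)(C(C)C)C(C)C)c2)cc1 | intermediate
13 | methyl 3-[(1S)-1-[3,5-bis(triisopropylsilyloxy)phenyl]-2-(4-hydroxyphenyl)ethyl]-4-hydroxybenzoate | Oc1ccc(C[C@H](c2cc(C(=O)OC)ccc2O)c2cc(O[Si](C(C)C)(C(C)C)C(C)C)cc(O[Si](C(C)C)(C(C)C)C(C)C)c2)cc1 | intermediate (key-step precursor)
14 | methyl 3-[(1S)-1-[3,5-bis(triisopropylsilyloxy)phenyl]-2-(4-oxocyclohexa-2,5-dien-1-ylidene)ethyl]-4-hydroxybenzoate (p-quinone methide) | O=C1C=CC(=C[C@H](c2cc(C(=O)OC)ccc2O)c2cc(O[Si](C(C)C)(C(C)C)C(C)C)cc(O[Si](C(C)C)(C(C)C)C(C)C)c2)C=C1 | intermediate (not isolated)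
15 | methyl (2S,3S)-3-[3,5-bis(triisopropylsilyloxy)phenyl]-2-(4-hydroxyphenyl)-2,3-dihydro-1-benzofuran-5-carboxylate (trans) | Oc1ccc([C@H]2Oc3ccc(C(=O)OC)cc3[C@@H]2c2cc(O[Si](C(C)C)(C(C)C)C(C)C)cc(O[Si](C(C)C)(C(C)C)C(C)C)c2)cc1 | intermediate (key-step product)
16 | methyl (2S,3S)-3-[3,5-bis(triisopropylsilyloxy)phenyl]-2-[4-(triisopropylsilyloxy)phenyl]-2,3-dihydro-1-benzofuran-5-carboxylate | CC(C)[Si](C(C)C)(C(C)C)Oc1ccc([C@H]2Oc3ccc(C(=O)OC)cc3[C@@H]2c2cc(O[Si](C(C)C)(C(C)C)C(C)C)cc(O[Si](C(C)C)(C(C)C)C(C)C)c2)cc1 | intermediate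
17 | {(2S,3S)-3-[3,5-bis(triisopropylsilyloxy)phenyl]-2-[4-(triisopropylsilyloxy)phenyl]-2,3-dihydro-1-benzofuran-5-yl}methanol | CC(C)[Si](C(C)C)(C(C)C)Oc1ccc([C@H]2Oc3ccc(CO)cc3[C@@H]2c2cc(O[Si](C(C)C)(C(C)C)C(C)C)cc(O[Si](C(C)C)(C(C)C)C(C)C)c2)cc1 | intermediate
18 | (2S,3S)-5-(bromomethyl)-3-[3,5-bis(triisopropylsilyloxy)phenyl]-2-[4-(triisopropylsilyloxy)phenyl]-2,3-dihydro-1-benzofuran | CC(C)[Si](C(C)C)(C(C)C)Oc1ccc([C@H]2Oc3ccc(CBr)cc3[C@@H]2c2cc(O[Si](C(C)C)(C(C)C)C(C)C)cc(O[Si](C(C)C)(C(C)C)C(C)C)c2)cc1 | intermediate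
19 | diethyl ({(2S,3S)-3-[3,5-bis(triisopropylsilyloxy)phenyl]-2-[4-(triisopropylsilyloxy)phenyl]-2,3-dihydro-1-benzofuran-5-yl}methyl)phosphonate | CC(C)[Si](C(C)C)(C(C)C)Oc1ccc([C@H]2Oc3ccc(CP(=O)(OCC)OCC)cc3[C@@H]2c2cc(O[Si](C(C)C)(C(C)C)C(C)C)cc(O[Si](C(C)C)(C(C)C)C(C)C)c2)cc1 | intermediate
20 | 3,5-dihydroxybenzaldehyde | O=Cc1cc(O)cc(O)c1 | starting material
21 | 3,5-bis(triisopropylsilyloxy)benzaldehyde | O=Cc1cc(O[Si](C(C)C)(C(C)C)C(C)C)cc(O[Si](C(C)C)(C(C)C)C(C)C)c1 | intermediate
22 | (2S,3S)-3-[3,5-bis(triisopropylsilyloxy)phenyl]-5-{(E)-2-[3,5-bis(triisopropylsilyloxy)phenyl]ethenyl}-2-[4-(triisopropylsilyloxy)phenyl]-2,3-dihydro-1-benzofuran | CC(C)[Si](C(C)C)(C(C)C)Oc1ccc([C@H]2Oc3ccc(/C=C/c4cc(O[Si](C(C)C)(C(C)C)C(C)C)cc(O[Si](C(C)C)(C(C)C)C(C)C)c4)cc3[C@@H]2c2cc(O[Si](C(C)C)(C(C)C)C(C)C)cc(O[Si](C(C)C)(C(C)C)C(C)C)c2)cc1 | intermediate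
23 | (2S,3S)-trans-delta-viniferin | Oc1ccc([C@H]2Oc3ccc(/C=C/c4cc(O)cc(O)c4)cc3[C@@H]2c2cc(O)cc(O)c2)cc1 | target

Total step count: 13. Longest linear sequence: 11 steps (1 → 2 → 5 → 12 → 13 → 15 → 16 → 17 → 18 → 19 → 22 → 23; steps 1, 2, 4, 5, 6, 7, 8, 9, 10, 12 and 13).

Steps most likely to fail

Step 6. The oxidised phenol ring may be captured at its ipso carbon, quinone methide 14 may tautomerise to the triarylethene with loss of C3, product 15 may be oxidised further to the benzofuran, or the anode may passivate. The fallback sets out from 13 and comes back at 15. It gives up the electrode for homogeneous hydride abstraction by a quinone: one equivalent of 2,3-dichloro-5,6-dicyano-1,4-benzoquinone in CH2Cl2–1,4-dioxane at 0 °C removes hydride from the benzylic C2–H of the free 4-alkylphenol. This gives the same quinone methide 14 with exact control of the oxidant, and 14 closes to 15. No compound outside the list is made (F0).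

Step 4. The activated alcohol may eliminate to the stilbene before coupling, or the catalyst may discriminate poorly between the faces of the ortho-substituted benzylic radical. The fallback sets out from 5 (with Grignard reagent 8 from 7) and comes back at 12. It replaces asymmetric catalysis by a racemic construction and a separation.
- Alcohol 5 is oxidised with Dess–Martin periodinane to the ketone methyl 4-(benzyloxy)-3-{[4-(benzyloxy)phenyl]acetyl}benzoate F1.
- Grignard reagent 8 is added at −78 °C in the presence of LaCl3·2LiCl to give the tertiary carbinol methyl 4-(benzyloxy)-3-{2-[4-(benzyloxy)phenyl]-1-[3,5-bis(triisopropylsilyloxy)phenyl]-1-hydroxyethyl}benzoate F2.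
- Ionic hydrogenation (Et3SiH, CF3CO2H, CH2Cl2, −40 °C) gives the racemic triarylethane methyl 4-(benzyloxy)-3-{2-[4-(benzyloxy)phenyl]-1-[3,5-bis(triisopropylsilyloxy)phenyl]ethyl}benzoate F3.
- Preparative chromatography on a chiral stationary phase (supercritical CO2) separates the enantiomers and delivers 12.

Step 9. The electron-rich p-alkoxybenzylic bromide may ionise and be lost to solvolysis or self-alkylation before the Arbuzov step. The fallback sets out from 17 and 21 and comes back at 22. It reverses the polarity of the olefination so that no activated halide is made on the advanced fragment.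
- Alcohol 17 is oxidised with MnO2 in CH2Cl2 to (2S,3S)-3-[3,5-bis(triisopropylsilyloxy)phenyl]-2-[4-(triisopropylsilyloxy)phenyl]-2,3-dihydro-1-benzofuran-5-carbaldehyde F4.
- Aldehyde 21 is reduced with NaBH4 in THF–EtOH to [3,5-bis(triisopropylsilyloxy)phenyl]methanol F5.
- Appel bromination (CBr4, PPh3) gives 1-(bromomethyl)-3,5-bis(triisopropylsilyloxy)benzene F6, a benzylic bromide without resonance activation.
- Heating with triethyl phosphite gives diethyl [3,5-bis(triisopropylsilyloxy)benzyl]phosphonate F7.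
- Horner–Wadsworth–Emmons olefination of F4 with the sodium salt of F7 (NaH, 15-crown-5, THF) gives 22.

Further compounds
F0 | step 6 | none | none
F1 | step 4 | methyl 4-(benzyloxy)-3-{[4-(benzyloxy)phenyl]acetyl}benzoate | COC(=O)c1ccc(OCc2ccccc2)c(C(=O)Cc2ccc(OCc3ccccc3)cc2)c1
F2 | step 4 | racemic methyl 4-(benzyloxy)-3-{2-[4-(benzyloxy)phenyl]-1-[3,5-bis(triisopropylsilyloxy)phenyl]-1-hydroxyethyl}benzoate | COC(=O)c1ccc(OCc2ccccc2)c(C(O)(Cc2ccc(OCc3ccccc3)cc2)c2cc(O[Si](C(C)C)(C(C)C)C(C)C)cc(O[Si](C(C)C)(C(C)C)C(C)C)c2)c1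
F3 | step 4 | racemic methyl 4-(benzyloxy)-3-{2-[4-(benzyloxy)phenyl]-1-[3,5-bis(triisopropylsilyloxy)phenyl]ethyl}benzoate | COC(=O)c1ccc(OCc2ccccc2)c(C(Cc2ccc(OCc3ccccc3)cc2)c2cc(O[Si](C(C)C)(C(C)C)C(C)C)cc(O[Si](C(C)C)(C(C)C)C(C)C)c2)c1
F4 | step 9 | (2S,3S)-3-[3,5-bis(triisopropylsilyloxy)phenyl]-2-[4-(triisopropylsilyloxy)phenyl]-2,3-dihydro-1-benzofuran-5-carbaldehyde | CC(C)[Si](C(C)C)(C(C)C)Oc1ccc([C@H]2Oc3ccc(C=O)cc3[C@@H]2c2cc(O[Si](C(C)C)(C(C)C)C(C)C)cc(O[Si](C(C)C)(C(C)C)C(C)C)c2)cc1
F5 | step 9 | [3,5-bis(triisopropylsilyloxy)phenyl]methanol | OCc1cc(O[Si](C(C)C)(C(C)C)C(C)C)cc(O[Si](C(C)C)(C(C)C)C(C)C)c1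
F6 | step 9 | 1-(bromomethyl)-3,5-bis(triisopropylsilyloxy)benzene | BrCc1cc(O[Si](C(C)C)(C(C)C)C(C)C)cc(O[Si](C(C)C)(C(C)C)C(C)C)c1
F7 | step 9 | diethyl [3,5-bis(triisopropylsilyloxy)benzyl]phosphonate | CCOP(=O)(Cc1cc(O[Si](C(C)C)(C(C)C)C(C)C)cc(O[Si](C(C)C)(C(C)C)C(C)C)c1)OCC
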